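The plan rests on cutting C4–C5 and C9–C10 of the decalin in one operation. C4 carries two identical CH2OH arms, is therefore not stereogenic, and can enter as the α-CH2 of an aldehyde. A chiral imidazolidinone and a one-electron oxidant then fold the acyclic dienal 15 into rings A and B, setting C5, C9 and C10 and placing the 8(17)-methylene through an allylsilane. The precursor is a farnesyl-like C13 chain: aldehyde, E-C5=C10 alkene, C8(CH2SiMe3)=C9 allylsilane, C12 pivalate. Formaldehyde later doubles the C4 formyl group; hydroboration at C8(17) and alkylation of a phenylthio lactone at C12 complete the aldehyde and the butenolide.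

Key step: step 8

Remarks on the chemistry (assumptions and design choices)
- Locants C1–C20 are labdane locants, used for the acyclic intermediates as well. In all bicyclic compounds the C10 methyl is anti to H5 (trans-decalin) and anti to H9 (C9 chain equatorial). A SMILES centre left unspecified means that both epimers are carried.
- Assumption: the sense of induction in step 8 is assigned from the usual shielding model of the imidazolidinone (aryl arm covers one face of the E radical cation). On that basis the (2R,5R) catalyst is chosen for (4S,5R,9R,10R)-16; the mirror-image catalyst would be used if the sense proved opposite.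
- Precursor design: the C12 oxygen is kept as an ester, because an ether there could capture a C8 cation as a tetrahydrofuran. The allylsilane must have C11 trans to C7 (Z by the sequence rule), and step 4 delivers this geometry. No free acid is added in step 8, to spare the allylsilane. The terminal alkene of 1 is the latent formyl carbon.

Step 1
Reactants: 1 hept-1-en-6-yne; 2 oxirane
Product: 5 (3E)-4-methylnona-3,8-dien-1-ol, via alkenylalane 3 (not isolated), via lithium alanate 4 (not isolated)
Conditions: Me3Al (2 equiv), Cp2ZrCl2 (0.2 equiv), CH2Cl2, 0 °C to rt; volatiles removed, hexane; n-BuLi, 0 °C; oxirane, THF, 0 °C to rt; 1 M HCl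
Reagents that add atoms: trimethylaluminium, C[Al](C)C
Why: Zirconium-catalysed syn-methylalumination of the terminal alkyne (Negishi carboalumination) is regio- and stereoselective and leaves the monosubstituted alkene untouched, and the derived alanate opens oxirane with retention at the alkenyl carbon, so the E geometry of the future C5=C10 bond is fixed here.

Step 2
Reactants: 5 (3E)-4-methylnona-3,8-dien-1-ol
Product: 6 (6E)-9-iodo-6-methylnona-1,6-diene
Conditions: PPh3, I2, imidazole, CH2Cl2, 0 °C to rt
Reagents that add atoms: iodine, [I][I]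
Why: Appel-type iodination under imidazole buffering converts the primary homoallylic alcohol into the iodide by SN2 displacement of the oxyphosphonium group without touching either alkene.

Step 3
Reactants: 6 (6E)-9-iodo-6-methylnona-1,6-diene; 7 2,3-dihydrofuran
Product: 9 5-[(3E)-4-methylnona-3,8-dien-1-yl]-2,3-dihydrofuran, via 5-lithio-2,3-dihydrofuran 8 (not isolated)
Conditions: 7 (1.5 equiv), t-BuLi, THF, −78 to 0 °C; then 6, −30 °C to rt; aq. NaHCO3
Reagents that add atoms: none
Why: Vinylic α-lithiation of the cyclic enol ether followed by SN2 alkylation with a primary iodide is an established route to 5-alkyl-2,3-dihydrofurans, including those from homoallylic iodides in isoprenoid chain extension.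

Step 4
Reactants: 9 5-[(3E)-4-methylnona-3,8-dien-1-yl]-2,3-dihydrofuran; 10 (trimethylsilyl)methylmagnesium chloride
Product: 11 (3Z,7E)-8-methyl-4-[(trimethylsilyl)methyl]trideca-3,7,12-trien-1-ol
Conditions: NiCl2(PPh3)2 (10 mol %), Me3SiCH2MgCl (3 equiv), PhMe, 80 °C; aq. NH4Cl
Reagents that add atoms: none
Why: Nickel-catalysed Kumada-type coupling at the enol-ether C–O bond (zerovalent nickel formed in situ inserts into the vinylic C–O bond) proceeds with retention with Grignard reagents that lack β-hydrogens, so CH2SiMe3 replaces oxygen cis to the CH2CH2OH arm and the C7 chain stays trans to C11, the geometry that later makes the C9 substituent equatorial.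

Step 5
Reactants: 11 (3Z,7E)-8-methyl-4-[(trimethylsilyl)methyl]trideca-3,7,12-trien-1-ol
Product: 12 (3Z,7E)-8-methyl-4-[(trimethylsilyl)methyl]trideca-3,7,12-trien-1-yl pivalate
Conditions: t-BuCOCl, pyridine, DMAP (cat.), CH2Cl2, 0 °C to rt
Reagents that add atoms: pivaloyl chloride, CC(C)(C)C(=O)Cl
Why: Acylation of the only hydroxyl group (nucleophilic catalysis by DMAP) installs an ester that survives the next three steps and, unlike an ether, cannot trap a cation at C8 in step 8.

Step 6
Reactants: 12 (3Z,7E)-8-methyl-4-[(trimethylsilyl)methyl]trideca-3,7,12-trien-1-yl pivalate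
Product: 14 (3Z,7E)-13-hydroxy-8-methyl-4-[(trimethylsilyl)methyl]trideca-3,7-dien-1-yl pivalate, via B-alkyl-9-BBN adduct 13 (not isolated)
Conditions: 9-BBN (1.2 equiv), THF, 0 °C to rt; then NaBO3·4H2O, H2O, rt
Reagents that add atoms: sodium perborate (NaBO3·4H2O, drawn as its peroxoborate dimer), [Na+].[Na+].O[B-]1(O)OO[B-](O)(O)OO1
Why: Anti-Markovnikov hydroboration–oxidation with the bulky 9-BBN takes the monosubstituted alkene far faster than the two trisubstituted ones, and perborate oxidation is mild enough for the pivalate and the allylsilane.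

Step 7
Reactants: 14 (3Z,7E)-13-hydroxy-8-methyl-4-[(trimethylsilyl)methyl]trideca-3,7-dien-1-yl pivalate
Product: 15 (3Z,7E)-8-methyl-13-oxo-4-[(trimethylsilyl)methyl]trideca-3,7-dien-1-yl pivalate
Conditions: (n-Pr4N)[RuO4] (5 mol %), N-methylmorpholine N-oxide (1.5 equiv), 4 Å MS, CH2Cl2, rt
Reagents that add atoms: none
Why: Ley–Griffith oxidation is neutral and stops at the aldehyde, so the acid-sensitive allylsilane, the alkenes and the ester are not at risk.

Step 8
Reactants: 15 (3Z,7E)-8-methyl-13-oxo-4-[(trimethylsilyl)methyl]trideca-3,7-dien-1-yl pivalate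
Product: 16 2-[(1R,4aR,5S,8aR)-5-formyl-8a-methyl-2-methylidenedecahydronaphthalen-1-yl]ethyl pivalate (labdane locants: 4S,5R,9R,10R; equatorial 4-formyl, 8(17)-ene, 12-pivalate)
Conditions: (2R,5R)-2-tert-butyl-3-methyl-5-(naphthalen-1-ylmethyl)imidazolidin-4-one·CF3CO2H (30 mol %), Cu(OTf)2 (2.5 equiv), CF3CO2Na (4 equiv), i-PrCN/DME, rt, 15 added over 8 h; aq. NaHCO3
Reagents that add atoms: none
Why: Proposed new method: condensation of 15 with the imidazolidinone gives an E-enamine that Cu(OTf)2 oxidises to a 3π-electron radical cation; its C4 adds to C5 of the C5=C10 alkene (ring A, 6-endo-trig), the tertiary C10 radical, or the C10 cation if divalent copper oxidises it first, adds to C9 of the allylsilane (ring B, 6-endo-trig), and the β-silyl C8 intermediate is oxidised and sheds Me3Si to leave the alkene only at C8(17), after which hydrolysis frees the catalyst. The closest known reaction type is the organo-SOMO polyene cyclisation of polyenals with this catalyst and oxidant, which ends on an arene, together with intra- and intermolecular SOMO α-allylation with allylsilanes; what is new is an allylsilane reached by a carbon-centred intermediate at the end of a cascade. C4 is set by the catalyst, whose naphthylmethyl arm covers one face of the radical cation while the iminium arm sits equatorial in the chair; C5 and C10 follow from the E geometry of C5=C10 in a chair–chair fold (trans ring fusion), and C9 from the C8=C9 geometry, in which C11 is trans to C7 and therefore becomes equatorial and cis to the C10 methyl. The step needs oxidation of the enamine in preference to the allylsilane (a mild copper oxidant), 6-endo over 5-exo closure (C10 and C8 are fully substituted), one alkene position (the β-silicon effect) and an intact terminator, which is why free acid is replaced by a CF3CO2Na buffer. The pivalate is kept on purpose because an ether oxygen on C12 could capture the C8 cation as a tetrahydrofuran.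

Step 9
Reactants: 16 bicyclic aldehyde pivalate; 17 formaldehyde
Product: 20 2-[(1R,4aS,8aS)-5,5-bis(hydroxymethyl)-8a-methyl-2-methylidenedecahydronaphthalen-1-yl]ethan-1-ol, via aldol adduct 18 (not isolated), via diol pivalate 19 (not isolated)
Conditions: aq. HCHO (37 %, 10 equiv), KOH (4 equiv), MeOH, 0 to 50 °C; then KOH (10 equiv), 65 °C; aq. HCl to pH 7
Reagents that add atoms: none
Why: Aldol–crossed Cannizzaro sequence (Tollens condensation): the only enolisable carbon, C4, adds to formaldehyde, the resulting non-enolisable aldehyde is reduced by hydride transfer from formaldehyde hydrate, and the excess hydroxide saponifies the pivalate in the same flask; C4 ceases to be a stereocentre, so its configuration in 16 is immaterial.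

Step 10
Reactants: 20 triol
Product: 21 18,19-O-isopropylidene acetal of 20 (spiro 2,2-dimethyl-1,3-dioxane at C4, 12-OH free)
Conditions: Me2C(OMe)2 (1.5 equiv), PPTS (cat.), acetone, rt; aq. NaHCO3
Reagents that add atoms: 2,2-dimethoxypropane, COC(C)(C)OC
Why: Acid-catalysed transacetalisation gives the six-membered isopropylidene acetal of the 1,3-diol selectively, leaves the isolated primary C12 hydroxyl free after work-up, and PPTS is too weak to isomerise the exocyclic alkene.

Step 11
Reactants: 21 acetonide alcohol
Product: 22 12-iodide corresponding to 21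
Conditions: PPh3, I2, imidazole (premixed), then 21, CH2Cl2, 0 °C to rt
Reagents that add atoms: iodine, [I][I]
Why: Appel-type iodination of the primary alcohol; because the phosphine–iodine adduct is formed first, no free iodine meets the C12-OH/8(17)-alkene pair (no iodoetherification), and imidazole protects the acetonide.

Step 12
Reactants: 23 3-bromodihydrofuran-2(3H)-one (racemic); 24 benzenethiol
Product: 25 3-(phenylsulfanyl)dihydrofuran-2(3H)-one (racemic)
Conditions: Et3N, CH2Cl2, 0 °C to rt
Reagents that add atoms: none
Why: SN2 displacement of the α-bromide by the thiolate gives the α-sulfenylated lactone that serves as a butenolide α-anion equivalent.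

Step 13
Reactants: 22 acetonide iodide; 25 3-(phenylsulfanyl)dihydrofuran-2(3H)-one
Product: 27 3-(phenylsulfanyl)dihydrofuran-2(3H)-one carrying at C3 the C12 terminus of the 22 skeleton (both C13 epimers), via lithium enolate 26 (not isolated)
Conditions: 25 (1.5 equiv), LiN(i-Pr)2, THF, −78 °C; then 22, DMPU, −78 °C to rt
Reagents that add atoms: none
Why: Alkylation of the sulfur-stabilised lactone enolate with an unhindered primary iodide (enolate SN2 alkylation) is a standard entry to 3-alkylbutenolides; the new quaternary centre forms as a mixture that is irrelevant because this carbon becomes sp2 in step 16.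

Step 14
Reactants: 27 alkylated phenylthio lactone
Product: 29 17-alcohol (8-CH2OH in place of the 8(17)-alkene of 27; C8 epimers), via B-alkyl-9-BBN adduct 28 (not isolated)
Conditions: 9-BBN (2.5 equiv), THF, rt to 45 °C; then NaBO3·4H2O, H2O, rt
Reagents that add atoms: sodium perborate (NaBO3·4H2O, drawn as its peroxoborate dimer), [Na+].[Na+].O[B-]1(O)OO[B-](O)(O)OO1
Why: Hydroboration–oxidation: 9-BBN adds its boron to the terminal carbon of the 1,1-disubstituted alkene and leaves the lactone and the thioether alone; hydrogen is expected to be delivered to C8 mainly from the face opposite the axial C10 methyl, but either C8 epimer serves because C8 is equilibrated in step 15.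

Step 15
Reactants: 29 17-alcohol
Product: 31 (8S)-17-aldehyde (formyl equatorial, trans to the C9 chain; C13 epimers), via C8-epimeric aldehyde 30 (not isolated)
Conditions: (COCl)2, DMSO, CH2Cl2, −78 °C; Et3N, to 0 °C; then DBU (0.3 equiv), CH2Cl2, rt
Reagents that add atoms: none
Why: Swern oxidation tolerates the thioether, and base-mediated enolisation (epimerisation) then places the formyl group equatorial, trans to the C9 chain and away from the syn-axial C10 methyl, so C8 is set under thermodynamic control.

Step 16
Reactants: 31 (8S)-17-aldehyde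
Product: 33 18,19-O-isopropylidene acetal of the target, via sulfoxide 32 (not isolated)
Conditions: mCPBA (1.0 equiv), CH2Cl2, −78 °C; then PhMe, 100 °C
Reagents that add atoms: none
Why: Sulfide oxidation at −78 °C is much faster than any reaction of the aldehyde, and thermal syn-elimination of the sulfoxide (sulfoxide pyrolysis) in α-alkyl-α-sulfinyl γ-lactones proceeds towards the ring CH2 to give the endocyclic butenolide.

Step 17
Reactants: 33 acetonide of the target
Product: 34 (1R,2S,4aS,8aS)-5,5-bis(hydroxymethyl)-8a-methyl-1-[2-(2-oxo-2,5-dihydrofuran-3-yl)ethyl]decahydronaphthalene-2-carbaldehyde (labdane locants: 5S,8S,9R,10S)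
Conditions: AcOH/THF/H2O (3:1:1), 40 °C
Reagents that add atoms: none
Why: Acid-catalysed acetal hydrolysis frees the 1,3-diol; the aldehyde already has its stable configuration and the butenolide is inert to dilute aqueous acid.

Compound list
1 | hept-1-en-6-yne | C=CCCCC#C | starting material
2 | oxirane | C1CO1 | starting material
3 | [(1E)-2-methylhepta-1,6-dien-1-yl]dimethylalane (formed in situ) | C=CCCC/C(C)=C/[Al](C)C | intermediate
4 | lithium butyl(dimethyl)[(1E)-2-methylhepta-1,6-dien-1-yl]alanate (formed in situ) | [Li+].CCCC[Al-](C)(C)/C=C(\C)CCCC=C | intermediate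
5 | (3E)-4-methylnona-3,8-dien-1-ol | OCC/C=C(\C)CCCC=C | intermediate
6 | (6E)-9-iodo-6-methylnona-1,6-diene | ICC/C=C(\C)CCCC=C | intermediate
7 | 2,3-dihydrofuran | C1CC=CO1 | starting material
8 | 5-lithio-2,3-dihydrofuran (formed in situ) | [Li]C1=CCCO1 | intermediate
9 | 5-[(3E)-4-methylnona-3,8-dien-1-yl]-2,3-dihydrofuran | C=CCCC/C(C)=C/CCC1=CCCO1 | intermediate
10 | (trimethylsilyl)methylmagnesium chloride | C[Si](C)(C)C[Mg]Cl | starting material
11 | (3Z,7E)-8-methyl-4-[(trimethylsilyl)methyl]trideca-3,7,12-trien-1-ol | C=CCCC/C(C)=C/CC/C(C[Si](C)(C)C)=C/CCO | intermediate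
12 | (3Z,7E)-8-methyl-4-[(trimethylsilyl)methyl]trideca-3,7,12-trien-1-yl pivalate | C=CCCC/C(C)=C/CC/C(C[Si](C)(C)C)=C/CCOC(=O)C(C)(C)C | intermediate
13 | B-alkyl-9-borabicyclo[3.3.1]nonane from 12, boron on the former terminal CH2 (formed in situ) | C1CC2CCCC(C1)B2CCCCC/C(C)=C/CC/C(C[Si](C)(C)C)=C/CCOC(=O)C(C)(C)C | intermediate
14 | (3Z,7E)-13-hydroxy-8-methyl-4-[(trimethylsilyl)methyl]trideca-3,7-dien-1-yl pivalate | OCCCCC/C(C)=C/CC/C(C[Si](C)(C)C)=C/CCOC(=O)C(C)(C)C | intermediate
15 | (3Z,7E)-8-methyl-13-oxo-4-[(trimethylsilyl)methyl]trideca-3,7-dien-1-yl pivalate (cyclisation precursor) | O=CCCCC/C(C)=C/CC/C(C[Si](C)(C)C)=C/CCOC(=O)C(C)(C)C | intermediate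
16 | 2-[(1R,4aR,5S,8aR)-5-formyl-8a-methyl-2-methylidenedecahydronaphthalen-1-yl]ethyl pivalate | C[C@@]12CCC[C@H](C=O)[C@H]1CCC(=C)[C@H]2CCOC(=O)C(C)(C)C | intermediate
17 | formaldehyde | C=O | starting material
18 | 2-[(1R,4aS,8aS)-5-formyl-5-(hydroxymethyl)-8a-methyl-2-methylidenedecahydronaphthalen-1-yl]ethyl pivalate, either epimer at labdane C4 (formed in situ) | C[C@@]12CCCC(CO)(C=O)[C@H]1CCC(=C)[C@H]2CCOC(=O)C(C)(C)C | intermediate
19 | 2-[(1R,4aS,8aS)-5,5-bis(hydroxymethyl)-8a-methyl-2-methylidenedecahydronaphthalen-1-yl]ethyl pivalate (formed in situ) | C[C@@]12CCCC(CO)(CO)[C@H]1CCC(=C)[C@H]2CCOC(=O)C(C)(C)C | intermediate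
20 | 2-[(1R,4aS,8aS)-5,5-bis(hydroxymethyl)-8a-methyl-2-methylidenedecahydronaphthalen-1-yl]ethan-1-ol | C[C@@]12CCCC(CO)(CO)[C@H]1CCC(=C)[C@H]2CCO | intermediate
21 | 18,19-O-isopropylidene acetal of 20 (spiro 2,2-dimethyl-1,3-dioxane at C4; 8(17)-ene; 12-OH) | C[C@@]12CCCC3(COC(C)(C)OC3)[C@H]1CCC(=C)[C@H]2CCO | intermediate
22 | 12-iodide corresponding to 21 | C[C@@]12CCCC3(COC(C)(C)OC3)[C@H]1CCC(=C)[C@H]2CCI | intermediate
23 | 3-bromodihydrofuran-2(3H)-one (racemic) | O=C1OCCC1Br | starting material
24 | benzenethiol | Sc1ccccc1 | starting material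
25 | 3-(phenylsulfanyl)dihydrofuran-2(3H)-one (racemic) | O=C1OCCC1Sc1ccccc1 | intermediate
26 | lithium enolate of 25 (formed in situ) | [Li+].[O-]C1=C(Sc2ccccc2)CCO1 | intermediate
27 | 3-(phenylsulfanyl)dihydrofuran-2(3H)-one bearing at C3 the 2-(bicyclic)ethyl group of 22 (C12–C13 bond; both C13 epimers) | C[C@@]12CCCC3(COC(C)(C)OC3)[C@H]1CCC(=C)[C@H]2CCC1(Sc2ccccc2)CCOC1=O | intermediate
28 | B-alkyl-9-borabicyclo[3.3.1]nonane from 27, boron on C17 (formed in situ; C8 and C13 epimers) | C[C@@]12CCCC3(COC(C)(C)OC3)[C@H]1CCC(CB4C5CCCC4CCC5)[C@H]2CCC1(Sc2ccccc2)CCOC1=O | intermediate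
29 | 17-alcohol: 27 with 8-CH2OH in place of the 8(17)-alkene (C8 and C13 epimers) | C[C@@]12CCCC3(COC(C)(C)OC3)[C@H]1CCC(CO)[C@H]2CCC1(Sc2ccccc2)CCOC1=O | intermediate
30 | 17-aldehyde as the C8 epimer mixture obtained directly from oxidation (formed in situ) | C[C@@]12CCCC3(COC(C)(C)OC3)[C@H]1CCC(C=O)[C@H]2CCC1(Sc2ccccc2)CCOC1=O | intermediate
31 | (8S)-17-aldehyde, formyl equatorial and trans to the C9 chain (C13 epimers) | C[C@@]12CCCC3(COC(C)(C)OC3)[C@H]1CC[C@H](C=O)[C@H]2CCC1(Sc2ccccc2)CCOC1=O | intermediate
32 | sulfoxide of 31 (formed in situ; epimers at sulfur and C13) | C[C@@]12CCCC3(COC(C)(C)OC3)[C@H]1CC[C@H](C=O)[C@H]2CCC1(S(=O)c2ccccc2)CCOC1=O | intermediate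
33 | 18,19-O-isopropylidene acetal of the target | C[C@@]12CCCC3(COC(C)(C)OC3)[C@H]1CC[C@H](C=O)[C@H]2CCC1=CCOC1=O | intermediate
34 | (1R,2S,4aS,8aS)-5,5-bis(hydroxymethyl)-8a-methyl-1-[2-(2-oxo-2,5-dihydrofuran-3-yl)ethyl]decahydronaphthalene-2-carbaldehyde | C[C@@]12CCCC(CO)(CO)[C@H]1CC[C@H](C=O)[C@H]2CCC1=CCOC1=O | target

Total step count: 17 (16 in the main line plus the one-step preparation of 25).
Longest linear sequence: 16 steps (steps 1–11 and 13–17, from hept-1-en-6-yne).

Steps most likely to fail

1. Step 8 (key step, beyond precedent).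
- What may go wrong: oxidation of the C10 radical and proton loss before ring B closes (monocyclic dienes), protodesilylation of the terminator in the acidifying medium, or weak facial control at C4.

2. Step 9.
- What may go wrong: hydride transfer to the hindered C4 aldehyde before the aldol addition has occurred (C4–H retained), or a slow aldol at the congested C4.
- Fallback: it sets out from 16 and returns at 20. It uses ester-enolate hydroxymethylation and hydride reduction instead of the one-pot aldol–Cannizzaro.
- Pinnick oxidation (NaClO2, NaH2PO4, 2-methylbut-2-ene) gives the C4 carboxylic acid F1, and Me3SiCHN2 in MeOH/PhMe gives the methyl ester F2.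
- LiN(i-Pr)2 (THF, −78 °C) gives the lithium ester enolate F3, which is trapped with gaseous formaldehyde to give the hydroxymethyl ester F4.
- LiAlH4 reduces the ester and removes the pivalate to give 20.

3. Step 14.
- What may go wrong: slow hydroboration of the hindered exocyclic alkene, or oxidation at sulfur or opening of the lactone during the oxidative work-up.
- Fallback: it sets out from 27 and returns at 33. It uses an epoxide rearrangement instead of hydroboration, with the butenolide made first.
- mCPBA (1 equiv, −78 °C) gives the sulfoxide F5, which is heated in toluene to the butenolide F6 that still carries the 8(17)-alkene.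
- mCPBA (NaHCO3, 0 °C) epoxidises only the electron-rich exocyclic alkene to the 8,17-epoxide F7.
- BF3·OEt2 (CH2Cl2, −78 °C) should effect Meinwald rearrangement (1,2-hydride shift from C17 to C8) to the C8 aldehyde as an epimer mixture F8, and DBU equilibrates it to 33.

Further compounds
F1 | step 9 | carboxylic acid from 16 (CO2H in place of CHO at C4) | C[C@@]12CCC[C@H](C(=O)O)[C@H]1CCC(=C)[C@H]2CCOC(=O)C(C)(C)C
F2 | step 9 | methyl ester of F1 | C[C@@]12CCC[C@H](C(=O)OC)[C@H]1CCC(=C)[C@H]2CCOC(=O)C(C)(C)C
F3 | step 9 | lithium enolate of F2 | [Li+].C[C@@]12CCCC(=C([O-])OC)[C@H]1CCC(=C)[C@H]2CCOC(=O)C(C)(C)C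
F4 | step 9 | 4-(hydroxymethyl) methyl ester (either C4 epimer) | C[C@@]12CCCC(CO)(C(=O)OC)[C@H]1CCC(=C)[C@H]2CCOC(=O)C(C)(C)C
F5 | step 14 | sulfoxide of 27 | C[C@@]12CCCC3(COC(C)(C)OC3)[C@H]1CCC(=C)[C@H]2CCC1(S(=O)c2ccccc2)CCOC1=O
F6 | step 14 | butenolide acetonide with the 8(17)-alkene | C[C@@]12CCCC3(COC(C)(C)OC3)[C@H]1CCC(=C)[C@H]2CCC1=CCOC1=O
F7 | step 14 | 8,17-epoxide of F6 (either face) | C[C@@]12CCCC3(COC(C)(C)OC3)[C@H]1CCC4(CO4)[C@H]2CCC1=CCOC1=O
F8 | step 14 | C8 epimer mixture of 33 | C[C@@]12CCCC3(COC(C)(C)OC3)[C@H]1CCC(C=O)[C@H]2CCC1=CCOC1=O
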